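**Retrosynthetic overview**

1. Numbering: lactone carbonyl C1, ring carbinol C5, chain end C26. The route rests on the carbinols C5 (in the ring), C7, C9 and C11 being all syn and separated by single CH2 groups (C6, C8, C10), so that C4–C11 is a head-to-tail chain of four acetaldehyde units.
2. The dihydropyranone (the only ring) is closed last, by lactonisation of C5–OH onto a Z-configured C1 ester. C2=C3 comes from an Ando olefination of the C3 aldehyde, and C11–C12 from pentadecylmagnesium bromide and the C11 aldehyde.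
3. C7–C8 and C9–C10, with the C7 and C9 stereocentres, come from a one-pot double Mukaiyama aldol of acetaldehyde tris(trimethylsilyl)silyl enol ether with the C3–C7 aldehyde that carries the C5 (Me3Si)3SiO group.
4. C5 is set by Noyori hydrogenation of the β-keto ester made from methyl acetoacetate dianion and benzyl chloromethyl ether (C3–C4 bond).

Key step: step 6

Remark: chlorotris(trimethylsilyl)silane, 1-bromopentadecane and ethyl 2-[bis(2-methylphenoxy)phosphoryl]acetate are taken as purchasable, and the tetrahydrofuran of step 5 serves as both reactant and solvent.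

**Route**

Step 1
Reactants: 1 methyl acetoacetate; 2 benzyl chloromethyl ether
Product: 4 methyl 5-(benzyloxy)-3-oxopentanoate, via acetoacetate dianion 3 (not isolated)
Conditions: NaH, THF, 0 °C; n-BuLi, 0 °C; then 2, −25 → 0 °C; dil. HCl
Reagents that add atoms: none
Why: Weiler dianion alkylation, in which the more basic terminal carbanion of the dianion displaces chloride from 2 and so forms the C3–C4 bond at the γ-carbon only.

Step 2
Reactants: 4 methyl 5-(benzyloxy)-3-oxopentanoate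
Product: 5 methyl (S)-5-(benzyloxy)-3-hydroxypentanoate
Conditions: H2 (50 atm), [RuCl(p-cymene)((S)-BINAP)]Cl (0.2 mol%), MeOH, 50 °C
Reagents that add atoms: none
Why: Noyori asymmetric hydrogenation of a β-keto ester, in which the ester-chelated ruthenium hydride carrying (S)-BINAP delivers hydrogen to one carbonyl face and should set C5 as S, while the benzyl ether is not touched by the homogeneous catalyst.

Step 3
Reactants: 5 methyl (S)-5-(benzyloxy)-3-hydroxypentanoate; 6 chlorotris(trimethylsilyl)silane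
Product: 7 methyl (S)-5-(benzyloxy)-3-{[tris(trimethylsilyl)silyl]oxy}pentanoate
Conditions: DMAP (1.3 equiv), CH2Cl2, rt
Reagents that add atoms: none
Why: DMAP-mediated O-silylation of a secondary alcohol with the chlorosilane, mild enough that the β-hydroxy ester neither eliminates nor epimerises.

Step 4
Reactants: 7 methyl (S)-5-(benzyloxy)-3-{[tris(trimethylsilyl)silyl]oxy}pentanoate
Product: 8 (S)-5-(benzyloxy)-3-{[tris(trimethylsilyl)silyl]oxy}pentanal
Conditions: iBu2AlH (1.1 equiv), CH2Cl2, −78 °C; MeOH, then aq. potassium sodium tartrate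
Reagents that add atoms: none
Why: partial reduction of an ester by iBu2AlH, whose tetrahedral aluminium acetal persists at −78 °C and releases the aldehyde only on work-up, the benzyl and silyl ethers being inert to the hydride.

Step 5
Reactants: 9 tetrahydrofuran; 6 chlorotris(trimethylsilyl)silane
Product: 11 acetaldehyde tris(trimethylsilyl)silyl enol ether [vinyloxy-tris(trimethylsilyl)silane], via lithium ethenolate 10 (not isolated)
Conditions: n-BuLi, THF, 25 °C, 16 h; then 6, 0 °C → rt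
Reagents that add atoms: none
Why: α-lithiation of tetrahydrofuran followed by [3+2] cycloreversion gives ethene and the lithium enolate of acetaldehyde, which the hard, bulky chlorosilane silylates on oxygen.

Step 6
Reactants: 8 (S)-5-(benzyloxy)-3-{[tris(trimethylsilyl)silyl]oxy}pentanal; 11 acetaldehyde tris(trimethylsilyl)silyl enol ether (2.3 equiv)
Product: 13 (3S,5S,7S)-9-(benzyloxy)-3,5,7-tris{[tris(trimethylsilyl)silyl]oxy}nonanal, via mono-aldol heptanal 12 (not isolated)
Conditions: HNTf2 (0.1 mol%), PhI (10 mol%), CH2Cl2, −40 °C → rt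
Reagents that add atoms: none
Why: HNTf2 protodesilylates a trace of 11 to (Me3Si)3SiNTf2, which activates the C7 aldehyde of 8; 11 adds (Mukaiyama aldol, C7–C8), a bulky silyl group ends up on the new C7 oxygen while the silyl cation is handed on to the next aldehyde, so 12 is released as a free aldehyde and the same cycle forms C9–C10 to give 13. This is the known triflimide-catalysed sequential aldehyde cross-aldol of acetaldehyde supersilyl enol ether, applied to a β-supersilyloxy aldehyde of the kind the reaction itself produces, with iodobenzene serving only as a weak donor that moderates the silyl triflimide. No ring is closed. C7 is set under control of the C5 silyloxy stereocentre and C9 under control of the new C7 silyloxy stereocentre: the very large β-(Me3Si)3SiO group shields one face of the silyl-activated aldehyde, and additions to such aldehydes are known to favour the 1,3-syn product (S at both new centres of 13 by the CIP rules). The step needs syn selectivity twice and a halt after exactly two additions; the first is secured by the β-silyloxy group next to each reacting carbonyl, the second by the stoichiometry of 11 and the falling reactivity of the increasingly hindered aldehyde. The benzyl ether and the Si–O and Si–Si bonds are inert to the trace of acid, and the non-basic medium excludes enolisation and β-elimination of the product aldehyde.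

Step 7
Reactants: 13 (3S,5S,7S)-9-(benzyloxy)-3,5,7-tris{[tris(trimethylsilyl)silyl]oxy}nonanal; 14 1-bromopentadecane
Product: 16 (3S,5S,7R,9R)-1-(benzyloxy)-3,5,7-tris{[tris(trimethylsilyl)silyl]oxy}tetracosan-9-ol, via pentadecylmagnesium bromide 15 (not isolated)
Conditions: 14, Mg, THF, 40 °C; then 13, CH2Cl2/THF, −78 → −40 °C; H2O
Reagents that add atoms: none
Why: Grignard addition to an aldehyde (C11–C12 bond), in which the β-(Me3Si)3SiO group at C9 should direct attack to the face that gives the 1,3-syn carbinol (C11 R), as reported for organomagnesium additions to β-supersilyloxy aldehydes, with any C11 epimer to be removed by chromatography.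

Step 8
Reactants: 16 (3S,5S,7R,9R)-1-(benzyloxy)-3,5,7-tris{[tris(trimethylsilyl)silyl]oxy}tetracosan-9-ol
Product: 17 (3S,5S,7R,9R)-1-(benzyloxy)-9-[(tert-butyldimethylsilyl)oxy]-3,5,7-tris{[tris(trimethylsilyl)silyl]oxy}tetracosane
Conditions: TBSOTf, 2,6-lutidine, CH2Cl2, −78 → 0 °C
Reagents that add atoms: tert-butyldimethylsilyl trifluoromethanesulfonate, CC(C)(C)[Si](C)(C)OS(=O)(=O)C(F)(F)F
Why: silyl triflate silylation, reactive enough for the hindered C11 alcohol, which masks it against the later oxidation and the basic olefination.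

Step 9
Reactants: 17 (3S,5S,7R,9R)-1-(benzyloxy)-9-[(tert-butyldimethylsilyl)oxy]-3,5,7-tris{[tris(trimethylsilyl)silyl]oxy}tetracosane
Product: 18 (3S,5S,7R,9R)-9-[(tert-butyldimethylsilyl)oxy]-3,5,7-tris{[tris(trimethylsilyl)silyl]oxy}tetracosan-1-ol
Conditions: H2 (1 atm), 10% Pd/C, EtOAc, rt
Reagents that add atoms: none
Why: heterogeneous hydrogenolysis of the benzyl ether, run in a non-protic solvent so that the silyl ethers and the Si–Si bonds should stay intact.

Step 10
Reactants: 18 (3S,5S,7R,9R)-9-[(tert-butyldimethylsilyl)oxy]-3,5,7-tris{[tris(trimethylsilyl)silyl]oxy}tetracosan-1-ol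
Product: 19 (3R,5R,7R,9R)-9-[(tert-butyldimethylsilyl)oxy]-3,5,7-tris{[tris(trimethylsilyl)silyl]oxy}tetracosanal
Conditions: Dess–Martin periodinane, CH2Cl2, 0 °C → rt
Reagents that add atoms: none
Why: Dess–Martin oxidation of the only free (primary) alcohol to the C3 aldehyde under near-neutral conditions that should not cause β-elimination of the C5 silyloxy group (the descriptors change by priority only).

Step 11
Reactants: 19 (3R,5R,7R,9R)-9-[(tert-butyldimethylsilyl)oxy]-3,5,7-tris{[tris(trimethylsilyl)silyl]oxy}tetracosanal; 20 ethyl 2-[bis(2-methylphenoxy)phosphoryl]acetate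
Product: 21 ethyl (2Z,5S,7S,9R,11R)-11-[(tert-butyldimethylsilyl)oxy]-5,7,9-tris{[tris(trimethylsilyl)silyl]oxy}hexacos-2-enoate
Conditions: 20, NaH, THF, 0 °C; then 19, −78 → 0 °C
Reagents that add atoms: none
Why: Ando variant of the Horner–Wadsworth–Emmons olefination, in which the electron-poor diaryl phosphonate eliminates fast from the kinetically formed adduct and should give the Z C2=C3 enoate, the low temperature protecting the β-silyloxy aldehyde from elimination.

Step 12
Reactants: 21 ethyl (2Z,5S,7S,9R,11R)-11-[(tert-butyldimethylsilyl)oxy]-5,7,9-tris{[tris(trimethylsilyl)silyl]oxy}hexacos-2-enoate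
Product: 23 (6S)-6-[(2R,4R,6R)-2,4,6-trihydroxyhenicosyl]-5,6-dihydro-2H-pyran-2-one, via tetrahydroxy Z-enoate 22 (not isolated)
Conditions: 48% aq. HF, MeCN/CH2Cl2, 0 °C → rt
Reagents that add atoms: none
Why: acidic fluoride cleavage of all four Si–O bonds frees the tetrol, whose C5 hydroxyl lies next to the Z-ester and should lactonise with loss of ethanol, the acidic medium keeping the C7 hydroxyl from adding to the enoate in an oxa-Michael reaction.

**Compound list**

1 | methyl acetoacetate | COC(=O)CC(C)=O | starting material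
2 | benzyl chloromethyl ether | ClCOCc1ccccc1 | starting material
3 | sodium lithium dianion of methyl acetoacetate | [Na+].[Li+].[CH2-]C(=O)[CH-]C(=O)OC | intermediate
4 | methyl 5-(benzyloxy)-3-oxopentanoate | COC(=O)CC(=O)CCOCc1ccccc1 | intermediate
5 | methyl (S)-5-(benzyloxy)-3-hydroxypentanoate | COC(=O)C[C@@H](O)CCOCc1ccccc1 | intermediate
6 | chlorotris(trimethylsilyl)silane | C[Si](C)(C)[Si](Cl)([Si](C)(C)C)[Si](C)(C)C | starting material
7 | methyl (S)-5-(benzyloxy)-3-{[tris(trimethylsilyl)silyl]oxy}pentanoate | COC(=O)C[C@@H](O[Si]([Si](C)(C)C)([Si](C)(C)C)[Si](C)(C)C)CCOCc1ccccc1 | intermediate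
8 | (S)-5-(benzyloxy)-3-{[tris(trimethylsilyl)silyl]oxy}pentanal | O=CC[C@@H](O[Si]([Si](C)(C)C)([Si](C)(C)C)[Si](C)(C)C)CCOCc1ccccc1 | intermediate
9 | tetrahydrofuran | C1CCOC1 | starting material
10 | lithium ethenolate | [Li+].[O-]C=C | intermediate
11 | acetaldehyde tris(trimethylsilyl)silyl enol ether | C=CO[Si]([Si](C)(C)C)([Si](C)(C)C)[Si](C)(C)C | intermediate
12 | (3S,5S)-7-(benzyloxy)-3,5-bis{[tris(trimethylsilyl)silyl]oxy}heptanal | O=CC[C@@H](O[Si]([Si](C)(C)C)([Si](C)(C)C)[Si](C)(C)C)C[C@@H](O[Si]([Si](C)(C)C)([Si](C)(C)C)[Si](C)(C)C)CCOCc1ccccc1 | intermediate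
13 | (3S,5S,7S)-9-(benzyloxy)-3,5,7-tris{[tris(trimethylsilyl)silyl]oxy}nonanal | O=CC[C@@H](O[Si]([Si](C)(C)C)([Si](C)(C)C)[Si](C)(C)C)C[C@@H](O[Si]([Si](C)(C)C)([Si](C)(C)C)[Si](C)(C)C)C[C@@H](O[Si]([Si](C)(C)C)([Si](C)(C)C)[Si](C)(C)C)CCOCc1ccccc1 | intermediate
14 | 1-bromopentadecane | CCCCCCCCCCCCCCCBr | starting material
15 | pentadecylmagnesium bromide | CCCCCCCCCCCCCCC[Mg]Br | intermediate
16 | (3S,5S,7R,9R)-1-(benzyloxy)-3,5,7-tris{[tris(trimethylsilyl)silyl]oxy}tetracosan-9-ol | CCCCCCCCCCCCCCC[C@@H](O)C[C@@H](O[Si]([Si](C)(C)C)([Si](C)(C)C)[Si](C)(C)C)C[C@@H](O[Si]([Si](C)(C)C)([Si](C)(C)C)[Si](C)(C)C)C[C@@H](O[Si]([Si](C)(C)C)([Si](C)(C)C)[Si](C)(C)C)CCOCc1ccccc1 | intermediate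
17 | (3S,5S,7R,9R)-1-(benzyloxy)-9-[(tert-butyldimethylsilyl)oxy]-3,5,7-tris{[tris(trimethylsilyl)silyl]oxy}tetracosane | CCCCCCCCCCCCCCC[C@@H](O[Si](C)(C)C(C)(C)C)C[C@@H](O[Si]([Si](C)(C)C)([Si](C)(C)C)[Si](C)(C)C)C[C@@H](O[Si]([Si](C)(C)C)([Si](C)(C)C)[Si](C)(C)C)C[C@@H](O[Si]([Si](C)(C)C)([Si](C)(C)C)[Si](C)(C)C)CCOCc1ccccc1 | intermediate
18 | (3S,5S,7R,9R)-9-[(tert-butyldimethylsilyl)oxy]-3,5,7-tris{[tris(trimethylsilyl)silyl]oxy}tetracosan-1-ol | CCCCCCCCCCCCCCC[C@@H](O[Si](C)(C)C(C)(C)C)C[C@@H](O[Si]([Si](C)(C)C)([Si](C)(C)C)[Si](C)(C)C)C[C@@H](O[Si]([Si](C)(C)C)([Si](C)(C)C)[Si](C)(C)C)C[C@@H](O[Si]([Si](C)(C)C)([Si](C)(C)C)[Si](C)(C)C)CCO | intermediate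
19 | (3R,5R,7R,9R)-9-[(tert-butyldimethylsilyl)oxy]-3,5,7-tris{[tris(trimethylsilyl)silyl]oxy}tetracosanal | CCCCCCCCCCCCCCC[C@@H](O[Si](C)(C)C(C)(C)C)C[C@@H](O[Si]([Si](C)(C)C)([Si](C)(C)C)[Si](C)(C)C)C[C@@H](O[Si]([Si](C)(C)C)([Si](C)(C)C)[Si](C)(C)C)C[C@@H](O[Si]([Si](C)(C)C)([Si](C)(C)C)[Si](C)(C)C)CC=O | intermediate
20 | ethyl 2-[bis(2-methylphenoxy)phosphoryl]acetate | CCOC(=O)CP(=O)(Oc1ccccc1C)Oc1ccccc1C | starting material
21 | ethyl (2Z,5S,7S,9R,11R)-11-[(tert-butyldimethylsilyl)oxy]-5,7,9-tris{[tris(trimethylsilyl)silyl]oxy}hexacos-2-enoate | CCCCCCCCCCCCCCC[C@@H](O[Si](C)(C)C(C)(C)C)C[C@@H](O[Si]([Si](C)(C)C)([Si](C)(C)C)[Si](C)(C)C)C[C@@H](O[Si]([Si](C)(C)C)([Si](C)(C)C)[Si](C)(C)C)C[C@@H](O[Si]([Si](C)(C)C)([Si](C)(C)C)[Si](C)(C)C)C/C=C\C(=O)OCC | intermediate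
22 | ethyl (2Z,5S,7S,9R,11R)-5,7,9,11-tetrahydroxyhexacos-2-enoate | CCCCCCCCCCCCCCC[C@@H](O)C[C@@H](O)C[C@@H](O)C[C@@H](O)C/C=C\C(=O)OCC | intermediate
23 | (6S)-6-[(2R,4R,6R)-2,4,6-trihydroxyhenicosyl]-5,6-dihydro-2H-pyran-2-one | CCCCCCCCCCCCCCC[C@@H](O)C[C@@H](O)C[C@@H](O)C[C@@H]1CC=CC(=O)O1 | target

**Step count and risks**

Total steps: 12. Longest linear sequence: 11 (steps 1–4 and 6–12; step 5 is a one-step branch).

The three steps most likely to fail:

1. Step 6. The cascade may stall after the first addition, run on to a third, or lose syn selectivity at the second, more hindered aldehyde. The fallback builds the same two carbinols one at a time under reagent control. It sets out from 8. Brown allylation with (+)-Ipc2B(allyl) (from (−)-α-pinene, made from (+)-Ipc2BOMe and allylmagnesium bromide; Et2O, −78 °C, ethanolamine work-up) should give (4R,6S)-8-(benzyloxy)-6-{[tris(trimethylsilyl)silyl]oxy}oct-1-en-4-ol F1. Silylation with 6 and DMAP would give the bis-silyl ether (4R,6S)-8-(benzyloxy)-4,6-bis{[tris(trimethylsilyl)silyl]oxy}oct-1-ene F2. Oxidative cleavage of the vinyl group (OsO4 cat., NaIO4, 2,6-lutidine, dioxane/H2O, chosen over ozone to spare the Si–Si bonds) would give aldehyde 12, now isolated. The same three operations on 12 would pass through (4R,6R,8S)-10-(benzyloxy)-6,8-bis{[tris(trimethylsilyl)silyl]oxy}dec-1-en-4-ol F3 and (4R,6R,8S)-10-(benzyloxy)-4,6,8-tris{[tris(trimethylsilyl)silyl]oxy}dec-1-ene F4, and the fallback comes back to the route at 13.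

2. Step 7. Facial selectivity at C11 may be poor, since the Grignard addition relies on 1,3-induction from one β-silyloxy group alone. The fallback sets C11 by reagent control and builds the chain afterwards. It sets out from 13. Allylation with the same (+)-Ipc2B(allyl) should give (4R,6R,8S,10S)-12-(benzyloxy)-6,8,10-tris{[tris(trimethylsilyl)silyl]oxy}dodec-1-en-4-ol F5. Cross-metathesis with 1-tetradecene (second-generation Grubbs catalyst, CH2Cl2, 40 °C) would give (3S,5S,7R,9R,11E)-1-(benzyloxy)-3,5,7-tris{[tris(trimethylsilyl)silyl]oxy}tetracos-11-en-9-ol F6. TBSOTf and 2,6-lutidine would give its silyl ether (3S,5S,7R,9R,11E)-1-(benzyloxy)-9-[(tert-butyldimethylsilyl)oxy]-3,5,7-tris{[tris(trimethylsilyl)silyl]oxy}tetracos-11-ene F7. The hydrogenation of step 9 (H2, Pd/C, EtOAc) then saturates the alkene and removes the benzyl group together, and the fallback comes back to the route at 18.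

3. Step 12. Cleavage of the three very hindered (Me3Si)3Si–O bonds by acid may be incomplete, and forcing it with basic fluoride on the finished enoate invites oxa-Michael addition of the C7 hydroxyl. The fallback removes the supersilyl groups before the enoate exists. It sets out from 16. Bu4NF in THF should give (3S,5S,7R,9R)-1-(benzyloxy)tetracosane-3,5,7,9-tetrol F8. 2,2-Dimethoxypropane with PPTS would give its 3,5:7,9-bis(acetonide) F9, in which both syn-diols sit in 1,3-dioxanes. Hydrogenolysis (H2, Pd/C, EtOAc) would give the bis(acetonide) primary alcohol F10, Dess–Martin oxidation the bis(acetonide) aldehyde F11, and Ando olefination with 20 the bis(acetonide) Z-enoate F12. Warm 80% aqueous AcOH (60 °C) would then remove both acetonides and lactonise, and the fallback comes back to the route at 23.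

**Further compounds**

F1 | step 6 | (4R,6S)-8-(benzyloxy)-6-{[tris(trimethylsilyl)silyl]oxy}oct-1-en-4-ol | C=CC[C@@H](O)C[C@@H](O[Si]([Si](C)(C)C)([Si](C)(C)C)[Si](C)(C)C)CCOCc1ccccc1
F2 | step 6 | (4R,6S)-8-(benzyloxy)-4,6-bis{[tris(trimethylsilyl)silyl]oxy}oct-1-ene | C=CC[C@@H](O[Si]([Si](C)(C)C)([Si](C)(C)C)[Si](C)(C)C)C[C@@H](O[Si]([Si](C)(C)C)([Si](C)(C)C)[Si](C)(C)C)CCOCc1ccccc1
F3 | step 6 | (4R,6R,8S)-10-(benzyloxy)-6,8-bis{[tris(trimethylsilyl)silyl]oxy}dec-1-en-4-ol | C=CC[C@@H](O)C[C@@H](O[Si]([Si](C)(C)C)([Si](C)(C)C)[Si](C)(C)C)C[C@@H](O[Si]([Si](C)(C)C)([Si](C)(C)C)[Si](C)(C)C)CCOCc1ccccc1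
F4 | step 6 | (4R,6R,8S)-10-(benzyloxy)-4,6,8-tris{[tris(trimethylsilyl)silyl]oxy}dec-1-ene | C=CC[C@@H](O[Si]([Si](C)(C)C)([Si](C)(C)C)[Si](C)(C)C)C[C@@H](O[Si]([Si](C)(C)C)([Si](C)(C)C)[Si](C)(C)C)C[C@@H](O[Si]([Si](C)(C)C)([Si](C)(C)C)[Si](C)(C)C)CCOCc1ccccc1
F5 | step 7 | (4R,6R,8S,10S)-12-(benzyloxy)-6,8,10-tris{[tris(trimethylsilyl)silyl]oxy}dodec-1-en-4-ol | C=CC[C@@H](O)C[C@@H](O[Si]([Si](C)(C)C)([Si](C)(C)C)[Si](C)(C)C)C[C@@H](O[Si]([Si](C)(C)C)([Si](C)(C)C)[Si](C)(C)C)C[C@@H](O[Si]([Si](C)(C)C)([Si](C)(C)C)[Si](C)(C)C)CCOCc1ccccc1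
F6 | step 7 | (3S,5S,7R,9R,11E)-1-(benzyloxy)-3,5,7-tris{[tris(trimethylsilyl)silyl]oxy}tetracos-11-en-9-ol | CCCCCCCCCCCC/C=C/C[C@@H](O)C[C@@H](O[Si]([Si](C)(C)C)([Si](C)(C)C)[Si](C)(C)C)C[C@@H](O[Si]([Si](C)(C)C)([Si](C)(C)C)[Si](C)(C)C)C[C@@H](O[Si]([Si](C)(C)C)([Si](C)(C)C)[Si](C)(C)C)CCOCc1ccccc1
F7 | step 7 | (3S,5S,7R,9R,11E)-1-(benzyloxy)-9-[(tert-butyldimethylsilyl)oxy]-3,5,7-tris{[tris(trimethylsilyl)silyl]oxy}tetracos-11-ene | CCCCCCCCCCCC/C=C/C[C@@H](O[Si](C)(C)C(C)(C)C)C[C@@H](O[Si]([Si](C)(C)C)([Si](C)(C)C)[Si](C)(C)C)C[C@@H](O[Si]([Si](C)(C)C)([Si](C)(C)C)[Si](C)(C)C)C[C@@H](O[Si]([Si](C)(C)C)([Si](C)(C)C)[Si](C)(C)C)CCOCc1ccccc1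
F8 | step 12 | (3S,5S,7R,9R)-1-(benzyloxy)tetracosane-3,5,7,9-tetrol | CCCCCCCCCCCCCCC[C@@H](O)C[C@@H](O)C[C@@H](O)C[C@@H](O)CCOCc1ccccc1
F9 | step 12 | 3,5:7,9-bis(acetonide) of F8 (all four centres unchanged) | CCCCCCCCCCCCCCC[C@@H]1C[C@H](C[C@@H]2C[C@H](CCOCc3ccccc3)OC(C)(C)O2)OC(C)(C)O1
F10 | step 12 | bis(acetonide) primary alcohol (debenzylated F9) | CCCCCCCCCCCCCCC[C@@H]1C[C@H](C[C@@H]2C[C@H](CCO)OC(C)(C)O2)OC(C)(C)O1
F11 | step 12 | bis(acetonide) aldehyde | CCCCCCCCCCCCCCC[C@@H]1C[C@H](C[C@@H]2C[C@H](CC=O)OC(C)(C)O2)OC(C)(C)O1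
F12 | step 12 | bis(acetonide) ethyl Z-enoate | CCCCCCCCCCCCCCC[C@@H]1C[C@H](C[C@@H]2C[C@H](C/C=C\C(=O)OCC)OC(C)(C)O2)OC(C)(C)O1
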